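**Assumption:** natural (−)-epicatechin is taken as a cheap bulk commercial starting material. "Upper", "middle" and "lower" unit name the three flavan units of the target, starting from the unit whose C4 is bonded to C8 of the next.

## Retrosynthetic overview

1. Target 8 is (−)-epicatechin-(4β→8)-(−)-epicatechin-(4β→6)-(−)-epicatechin. Global hydrogenolysis leads back to dodeca-O-benzyl trimer 7, which carries bromine at C8 of the upper and lower units.
2. C4(middle)–C6(lower) bond: cation from the C4–O ether 6 of a bromine-capped dimer plus 8-bromo monomer 3. Bromine blocks C8, so only C6 is open.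
3. Key C–O disconnection: the C4–O bond of 6 comes from direct C4–H etherification of dimer 5 (new step). The same C–H to C–O logic gives monomer ether 4 from 3.
4. C4(upper)–C8(middle) bond: capped ether 4 plus tetra-O-benzyl epicatechin 2.
5. No ring is built. Rings A, B and C of all three units come intact from 1, and the units are joined upper–middle first, middle–lower second.

## Route

Step 1
Reactants: 1 (−)-epicatechin
Product: 2 5,7,3',4'-tetra-O-benzyl-(−)-epicatechin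
Conditions: BnBr (4.4 equiv), K2CO3 (5 equiv), DMF, 0 °C to rt, Ar
Reagents that add atoms: benzyl bromide BrCc1ccccc1
Why: Williamson etherification; K2CO3 deprotonates only the four phenols, so the secondary 3-OH stays free and the 2R,3R centres are untouched at or below rt.

Step 2
Reactants: 2 5,7,3',4'-tetra-O-benzyl-(−)-epicatechin
Product: 3 8-bromo-5,7,3',4'-tetra-O-benzyl-(−)-epicatechin
Conditions: NBS (1.0 equiv), CH2Cl2, −45 °C to rt
Reagents that add atoms: N-bromosuccinimide O=C1CCC(=O)N1Br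
Why: electrophilic aromatic bromination at C8, the most nucleophilic position of the 5,7-dialkoxy ring A; the bromine then serves as the C8 block in both the upper and the lower unit.

Step 3
Reactants: 3 8-bromo-5,7,3',4'-tetra-O-benzyl-(−)-epicatechin
Product: 4 8-bromo-5,7,3',4'-tetra-O-benzyl-4β-(2-ethoxyethoxy)-(−)-epicatechin
Conditions: DDQ (2 equiv), HOCH2CH2OEt (5 equiv), CH2Cl2, rt
Reagents that add atoms: 2-ethoxyethanol CCOCCO
Why: oxidative benzylic C–H etherification; DDQ abstracts hydride from C4 to give a cation stabilised by O1, O5 and O7, and the alcohol adds anti to the axial 3-OH, forming the C4–O bond as the 4β (3,4-trans, 4S) ether.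

Step 4
Reactants: 4 8-bromo-5,7,3',4'-tetra-O-benzyl-4β-(2-ethoxyethoxy)-(−)-epicatechin; 2 5,7,3',4'-tetra-O-benzyl-(−)-epicatechin
Product: 5 [8-bromo-5,7,3',4'-tetra-O-benzyl-(−)-epicatechin]-(4β→8)-[5,7,3',4'-tetra-O-benzyl-(−)-epicatechin]
Conditions: 2 (3 equiv), TMSOTf (0.3 equiv), 4 Å molecular sieves, CH2Cl2, −78 to −40 °C
Reagents that add atoms: none
Why: Lewis-acid ionisation of the C4–O bond followed by Friedel–Crafts alkylation at C8 of 2; attack anti to the 3-OH sets the upper C4 as 4β, and the bromine cap prevents self-condensation of the electrophile.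

Step 5
Reactants: 5 [8-bromo-5,7,3',4'-tetra-O-benzyl-(−)-epicatechin]-(4β→8)-[5,7,3',4'-tetra-O-benzyl-(−)-epicatechin]
Product: 6 [8-bromo-5,7,3',4'-tetra-O-benzyl-(−)-epicatechin]-(4β→8)-[5,7,3',4'-tetra-O-benzyl-4β-(2-ethoxyethoxy)-(−)-epicatechin]
Conditions: DDQ (2 equiv), HOCH2CH2OEt (10 equiv), CH2Cl2, 0 °C to rt
Reagents that add atoms: 2-ethoxyethanol CCOCCO
Why: Proposed new method: terminal-unit-selective dehydrogenative C4–H etherification of a bromine-capped 4→8 flavan dimer; hydride should leave only from the quasi-axial H-4 of the lower CH2, which is aligned with the π system of its electron-rich, bromine-free ring A, whereas the interflavan H-4 is quasi-equatorial, lies near the nodal plane of both flanking arenes and sits on the bromine-deactivated unit; the cation is then trapped by the alcohol anti to the 3-OH to form the 4β C–O bond, the closest known reaction being the DDQ-mediated C4–H alkoxylation of monomeric tetra-O-benzyl flavan-3-ols as in step 3.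

Step 6
Reactants: 6 [8-bromo-5,7,3',4'-tetra-O-benzyl-(−)-epicatechin]-(4β→8)-[5,7,3',4'-tetra-O-benzyl-4β-(2-ethoxyethoxy)-(−)-epicatechin]; 3 8-bromo-5,7,3',4'-tetra-O-benzyl-(−)-epicatechin
Product: 7 [8-bromo-5,7,3',4'-tetra-O-benzyl-(−)-epicatechin]-(4β→8)-[5,7,3',4'-tetra-O-benzyl-(−)-epicatechin]-(4β→6)-[8-bromo-5,7,3',4'-tetra-O-benzyl-(−)-epicatechin]
Conditions: 6 added slowly to 3 (5 equiv), TMSOTf (0.5 equiv), 4 Å molecular sieves, CH2Cl2, −40 to −20 °C
Reagents that add atoms: none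
Why: Friedel–Crafts alkylation in which the C8 bromine of 3 leaves C6 as the only open ring A position, so the 4→6 bond forms regiospecifically and anti to the 3-OH (4β), while the capped dimer has no free C8 and slow addition to excess 3 suppresses its self-condensation.

Step 7
Reactants: 7 [8-bromo-5,7,3',4'-tetra-O-benzyl-(−)-epicatechin]-(4β→8)-[5,7,3',4'-tetra-O-benzyl-(−)-epicatechin]-(4β→6)-[8-bromo-5,7,3',4'-tetra-O-benzyl-(−)-epicatechin]
Product: 8 (−)-epicatechin-(4β→8)-(−)-epicatechin-(4β→6)-(−)-epicatechin (CNP0178679.3)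
Conditions: H2 (1 atm), Pd(OH)2/C, Et3N (2.2 equiv), THF/MeOH/H2O, rt; Sephadex LH-20
Reagents that add atoms: none
Why: catalytic hydrogenolysis cleaves the twelve benzyl ethers and both aryl C–Br bonds in one operation, Et3N captures the HBr that would otherwise cleave the acid-labile interflavan bonds, and no stereocentre is touched.

## Compound list

1 | (−)-epicatechin, (2R,3R)-2-(3,4-dihydroxyphenyl)chromane-3,5,7-triol, 2,3-cis | Oc1cc(O)c2c(c1)O[C@H](c1ccc(O)c(O)c1)[C@H](O)C2 | starting material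

2 | 5,7,3',4'-tetra-O-benzyl-(−)-epicatechin, (2R,3R), 3-OH free | O(Cc1ccccc1)c1cc(OCc2ccccc2)c2c(c1)O[C@H](c1ccc(OCc3ccccc3)c(OCc3ccccc3)c1)[C@H](O)C2 | intermediate

3 | 8-bromo-5,7,3',4'-tetra-O-benzyl-(−)-epicatechin, (2R,3R) | O(Cc1ccccc1)c1cc(OCc2ccccc2)c2c(c1Br)O[C@H](c1ccc(OCc3ccccc3)c(OCc3ccccc3)c1)[C@H](O)C2 | intermediate

4 | 8-bromo-5,7,3',4'-tetra-O-benzyl-4β-(2-ethoxyethoxy)-(−)-epicatechin, (2R,3R,4S), 2,3-cis-3,4-trans | O(Cc1ccccc1)c1cc(OCc2ccccc2)c2c(c1Br)O[C@H](c1ccc(OCc3ccccc3)c(OCc3ccccc3)c1)[C@H](O)[C@H]2OCCOCC | intermediate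

5 | [8-bromo-5,7,3',4'-tetra-O-benzyl-(−)-epicatechin]-(4β→8)-[5,7,3',4'-tetra-O-benzyl-(−)-epicatechin]; both units 2,3-cis, upper unit 3,4-trans, both 3-OH free | O(Cc1ccccc1)c1cc(OCc2ccccc2)c2c(c1Br)O[C@H](c1ccc(OCc3ccccc3)c(OCc3ccccc3)c1)[C@H](O)[C@H]2c1c(OCc2ccccc2)cc(OCc2ccccc2)c2c1O[C@H](c1ccc(OCc3ccccc3)c(OCc3ccccc3)c1)[C@H](O)C2 | intermediate

6 | [8-bromo-5,7,3',4'-tetra-O-benzyl-(−)-epicatechin]-(4β→8)-[5,7,3',4'-tetra-O-benzyl-4β-(2-ethoxyethoxy)-(−)-epicatechin]; ether on C4 of the lower unit, 3,4-trans | O(Cc1ccccc1)c1cc(OCc2ccccc2)c2c(c1Br)O[C@H](c1ccc(OCc3ccccc3)c(OCc3ccccc3)c1)[C@H](O)[C@H]2c1c(OCc2ccccc2)cc(OCc2ccccc2)c2c1O[C@H](c1ccc(OCc3ccccc3)c(OCc3ccccc3)c1)[C@H](O)[C@H]2OCCOCC | intermediate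

7 | [8-bromo-5,7,3',4'-tetra-O-benzyl-(−)-epicatechin]-(4β→8)-[5,7,3',4'-tetra-O-benzyl-(−)-epicatechin]-(4β→6)-[8-bromo-5,7,3',4'-tetra-O-benzyl-(−)-epicatechin]; all units 2,3-cis, both interflavan bonds 3,4-trans, three 3-OH free | O(Cc1ccccc1)c1cc(OCc2ccccc2)c2c(c1Br)O[C@H](c1ccc(OCc3ccccc3)c(OCc3ccccc3)c1)[C@H](O)[C@H]2c1c(OCc2ccccc2)cc(OCc2ccccc2)c2c1O[C@H](c1ccc(OCc3ccccc3)c(OCc3ccccc3)c1)[C@H](O)[C@H]2c1c(OCc2ccccc2)c(Br)c2c(c1OCc3ccccc3)C[C@@H](O)[C@@H](c1ccc(OCc3ccccc3)c(OCc3ccccc3)c1)O2 | intermediate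

8 | (−)-epicatechin-(4β→8)-(−)-epicatechin-(4β→6)-(−)-epicatechin; upper unit (2R,3R,4R), middle unit (2R,3R,4S), lower unit (2R,3R) | Oc1cc(O)c2c(c1)O[C@H](c1ccc(O)c(O)c1)[C@H](O)[C@H]2c1c(O)cc(O)c2c1O[C@H](c1ccc(O)c(O)c1)[C@H](O)[C@H]2c1c(O)cc2c(c1O)C[C@@H](O)[C@@H](c1ccc(O)c(O)c1)O2 | target

## Step count and risks

Total step count: 7. Longest linear sequence: 7 steps (1 → 2 → 3 → 4 → 5 → 6 → 7 → 8); 2 and 3 re-enter as coupling partners. A six-step variant that uses one uncapped C4 ether for both couplings was not adopted, because an electrophile with a free C8 would oligomerise faster than it alkylates the weakly nucleophilic C6.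

The three steps most likely to fail:

1. **Step 5 (new C–H etherification of the dimer).** Risk: hydride abstraction at the doubly benzylic interflavan C–H, or low conversion. The fallback uses known chemistry and installs the C4 leaving group of the middle unit at the monomer stage, kept latent as a thioether (orthogonal oxygen/sulfur activation). It sets out from 2. DDQ and 2-ethoxyethanol give 5,7,3',4'-tetra-O-benzyl-4β-(2-ethoxyethoxy)-(−)-epicatechin F1. Exchange with 2,6-dimethylbenzenethiol under BF3·OEt2 gives 5,7,3',4'-tetra-O-benzyl-4β-[(2,6-dimethylphenyl)sulfanyl]-(−)-epicatechin F2. BF3·OEt2 at −78 °C ionises only the C4–O bond of 4, which alkylates C8 of F2 to give [8-bromo-5,7,3',4'-tetra-O-benzyl-(−)-epicatechin]-(4β→8)-[5,7,3',4'-tetra-O-benzyl-4β-[(2,6-dimethylphenyl)sulfanyl]-(−)-epicatechin] F3. AgBF4 then activates the C4–S bond of F3 in the presence of excess 3 and gives 7, where the fallback rejoins the route; 6 is bypassed.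

2. **Step 6 (C6 alkylation by the dimeric cation).** Risk: C6 of 3 is a weak nucleophile, and the free C6 positions of 6 or reversible O-alkylation of the 3-OH groups may compete. The fallback reverses the order of bond formation so that the 4→6 bond is made between monomers, where a large excess of 3 is affordable. It sets out from 2. DDQ and ethylene glycol give 5,7,3',4'-tetra-O-benzyl-4β-(2-hydroxyethoxy)-(−)-epicatechin F4. Slow addition of F4 to 3 (6 equiv) and TiCl4 in CH2Cl2/THF at 0 °C gives [5,7,3',4'-tetra-O-benzyl-(−)-epicatechin]-(4β→6)-[8-bromo-5,7,3',4'-tetra-O-benzyl-(−)-epicatechin] F5. The only strongly nucleophilic position of F5 is C8 of its upper unit, which is alkylated by capped ether 4 (TMSOTf, CH2Cl2, −78 °C) to give 7, where the fallback rejoins the route.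

3. **Step 7 (fourteen reductive cleavages in one pot).** Risk: incomplete debromination, or acid-induced interflavan cleavage by the HBr released. The fallback separates the two events. It sets out from 7. n-BuLi (8 equiv, THF, −78 °C, then MeOH) performs bromine–lithium exchange and protonation to give [5,7,3',4'-tetra-O-benzyl-(−)-epicatechin]-(4β→8)-[5,7,3',4'-tetra-O-benzyl-(−)-epicatechin]-(4β→6)-[5,7,3',4'-tetra-O-benzyl-(−)-epicatechin] F6. F6 is hydrogenolysed without base (H2, Pd(OH)2/C, THF/MeOH/H2O) and the fallback rejoins the route at 8.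

## Further compounds

F1 | step 5 | 5,7,3',4'-tetra-O-benzyl-4β-(2-ethoxyethoxy)-(−)-epicatechin | O(Cc1ccccc1)c1cc(OCc2ccccc2)c2c(c1)O[C@H](c1ccc(OCc3ccccc3)c(OCc3ccccc3)c1)[C@H](O)[C@H]2OCCOCC

F2 | step 5 | 5,7,3',4'-tetra-O-benzyl-4β-[(2,6-dimethylphenyl)sulfanyl]-(−)-epicatechin | O(Cc1ccccc1)c1cc(OCc2ccccc2)c2c(c1)O[C@H](c1ccc(OCc3ccccc3)c(OCc3ccccc3)c1)[C@H](O)[C@H]2Sc1c(C)cccc1C

F3 | step 5 | [8-bromo-5,7,3',4'-tetra-O-benzyl-(−)-epicatechin]-(4β→8)-[5,7,3',4'-tetra-O-benzyl-4β-[(2,6-dimethylphenyl)sulfanyl]-(−)-epicatechin] | O(Cc1ccccc1)c1cc(OCc2ccccc2)c2c(c1Br)O[C@H](c1ccc(OCc3ccccc3)c(OCc3ccccc3)c1)[C@H](O)[C@H]2c1c(OCc2ccccc2)cc(OCc2ccccc2)c2c1O[C@H](c1ccc(OCc3ccccc3)c(OCc3ccccc3)c1)[C@H](O)[C@H]2Sc1c(C)cccc1C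

F4 | step 6 | 5,7,3',4'-tetra-O-benzyl-4β-(2-hydroxyethoxy)-(−)-epicatechin | O(Cc1ccccc1)c1cc(OCc2ccccc2)c2c(c1)O[C@H](c1ccc(OCc3ccccc3)c(OCc3ccccc3)c1)[C@H](O)[C@H]2OCCO

F5 | step 6 | [5,7,3',4'-tetra-O-benzyl-(−)-epicatechin]-(4β→6)-[8-bromo-5,7,3',4'-tetra-O-benzyl-(−)-epicatechin] | O(Cc1ccccc1)c1cc(OCc2ccccc2)c2c(c1)O[C@H](c1ccc(OCc3ccccc3)c(OCc3ccccc3)c1)[C@H](O)[C@H]2c1c(OCc2ccccc2)c(Br)c2c(c1OCc3ccccc3)C[C@@H](O)[C@@H](c1ccc(OCc3ccccc3)c(OCc3ccccc3)c1)O2

F6 | step 7 | [5,7,3',4'-tetra-O-benzyl-(−)-epicatechin]-(4β→8)-[5,7,3',4'-tetra-O-benzyl-(−)-epicatechin]-(4β→6)-[5,7,3',4'-tetra-O-benzyl-(−)-epicatechin] | O(Cc1ccccc1)c1cc(OCc2ccccc2)c2c(c1)O[C@H](c1ccc(OCc3ccccc3)c(OCc3ccccc3)c1)[C@H](O)[C@H]2c1c(OCc2ccccc2)cc(OCc2ccccc2)c2c1O[C@H](c1ccc(OCc3ccccc3)c(OCc3ccccc3)c1)[C@H](O)[C@H]2c1c(OCc2ccccc2)cc2c(c1OCc3ccccc3)C[C@@H](O)[C@@H](c1ccc(OCc3ccccc3)c(OCc3ccccc3)c1)O2
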